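**Plan**
1. Retrosynthesis: the four benzyl ethers are cut last. Ring C of the flavanone is then cut at O1–C8a and at C2–C3, giving aldehyde 12 (ring B, the diaryl ether and the complete benzylated flavone unit) and silyl enol ether 4 (ring A with fluorine at the future C8a).
2. Enabling feature: the C4 carbonyl sits on ring A ortho to C8a. It makes C3 an enolate carbon for the aldehyde carbon C2 and activates C8a–F for attack by the C2 oxygen; the 5- and 7-oxygens are meta to C8a and do not oppose the substitution.
3. Ring A piece (steps 1–3): lithiation–acetylation of 3,5-difluoroanisole, exchange of one fluoride for benzyl oxide, silyl enol ether.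
4. Aldehyde piece (steps 4–7): acetal of 4-(benzyloxy)-3-hydroxybenzaldehyde, diaryl ether by SNAr on 4-fluorobenzaldehyde, chalcone, oxidative closure to the flavone and release of the formyl group.
5. Step 8 joins the halves and closes ring C in one operation; step 9 removes the benzyl groups.
6. Stereochemistry: the only stereocentre, C2 (S), is set in step 8 by a chiral ammonium cation paired with the enolate; the neutral hydrogenolysis that follows does not touch it.

Key step: step 8

Assumption: the (S,S) cation named in step 8 is taken to guide the enolate to the Si face of the aldehyde; should a first run show the opposite sense, the (R,R) salt takes its place with no other change.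

Step 1
Reactants: 1 3,5-difluoroanisole
Product: 2 1-(2,6-difluoro-4-methoxyphenyl)ethanone
Conditions: n-BuLi, THF, −78 °C; then MeC(O)N(OMe)Me, −78 → 0 °C; 1 M HCl
Reagents that add atoms: N-methoxy-N-methylacetamide, CC(=O)N(C)OC
Why: Directed ortho-lithiation occurs at the carbon between the two fluorines, the most acidic position, and the aryllithium is acylated once by the N-methoxy-N-methylamide (Weinreb ketone synthesis), whose chelated adduct collapses only on work-up.

Step 2
Reactants: 2 1-(2,6-difluoro-4-methoxyphenyl)ethanone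
Product: 3 1-[2-(benzyloxy)-6-fluoro-4-methoxyphenyl]ethanone
Conditions: BnOH (1.2 equiv), KOt-Bu (1.1 equiv), THF, 0 → 50 °C
Reagents that add atoms: benzyl alcohol, OCc1ccccc1
Why: Nucleophilic aromatic substitution (SNAr) of one fluoride ortho to the acetyl group by benzyl oxide; the benzyloxy group then deactivates the ring, so the second fluoride should be kept.

Step 3
Reactants: 3 1-[2-(benzyloxy)-6-fluoro-4-methoxyphenyl]ethanone
Product: 4 {1-[2-(benzyloxy)-6-fluoro-4-methoxyphenyl]ethenyloxy}trimethylsilane
Conditions: TMSOTf, Et3N, CH2Cl2, 0 °C; pentane extraction, used at once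
Reagents that add atoms: trimethylsilyl trifluoromethanesulfonate, C[Si](C)(C)OS(=O)(=O)C(F)(F)F
Why: Soft enolisation and O-silylation of the methyl ketone (silyl enol ether formation), for which only one regiochemistry is possible.

Step 4
Reactants: 5 4-(benzyloxy)-3-hydroxybenzaldehyde
Product: 6 2-(benzyloxy)-5-(1,3-dioxolan-2-yl)phenol
Conditions: ethylene glycol, p-TsOH (cat.), toluene, reflux, water separator
Reagents that add atoms: ethylene glycol, OCCO
Why: Acid-catalysed acetalisation masks the formyl group of ring B, so that only the formyl group brought in at step 5 enters the chalcone condensation.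

Step 5
Reactants: 6 2-(benzyloxy)-5-(1,3-dioxolan-2-yl)phenol; 7 4-fluorobenzaldehyde
Product: 8 4-[2-(benzyloxy)-5-(1,3-dioxolan-2-yl)phenoxy]benzaldehyde
Conditions: K2CO3, DMF, 110 °C
Reagents that add atoms: none
Why: SNAr of the fluoride para to the formyl group by the phenoxide gives the diaryl ether, and the dioxolane is stable to carbonate.

Step 6
Reactants: 8 4-[2-(benzyloxy)-5-(1,3-dioxolan-2-yl)phenoxy]benzaldehyde; 9 1-[2,4-bis(benzyloxy)-6-hydroxyphenyl]ethanone
Product: 10 (E)-1-[2,4-bis(benzyloxy)-6-hydroxyphenyl]-3-{4-[2-(benzyloxy)-5-(1,3-dioxolan-2-yl)phenoxy]phenyl}prop-2-en-1-one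
Conditions: KOH, EtOH–THF, rt; aq. NH4Cl work-up
Reagents that add atoms: none
Why: Claisen–Schmidt condensation of the methyl ketone with the free formyl group should give the E-chalcone, the acetal being inert to hydroxide.

Step 7
Reactants: 10 (E)-1-[2,4-bis(benzyloxy)-6-hydroxyphenyl]-3-{4-[2-(benzyloxy)-5-(1,3-dioxolan-2-yl)phenoxy]phenyl}prop-2-en-1-one
Product: 12 4-(benzyloxy)-3-{4-[5,7-bis(benzyloxy)-4-oxo-4H-chromen-2-yl]phenoxy}benzaldehyde, via flavone acetal 11 (not isolated)
Conditions: I2 (10 mol%), DMSO, 125 °C; then 2 M HCl, THF, rt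
Reagents that add atoms: water, O
Why: Iodine-catalysed oxidative cyclisation of the 2'-hydroxychalcone (oxa-Michael closure, α-iodination and loss of HI, with dimethyl sulfoxide as terminal oxidant) gives the flavone, and acid hydrolysis of the dioxolane then frees the formyl group of ring B.

Step 8
Reactants: 12 4-(benzyloxy)-3-{4-[5,7-bis(benzyloxy)-4-oxo-4H-chromen-2-yl]phenoxy}benzaldehyde; 4 {1-[2-(benzyloxy)-6-fluoro-4-methoxyphenyl]ethenyloxy}trimethylsilane (1.3 equiv)
Product: 15 (2S)-5-(benzyloxy)-2-(4-(benzyloxy)-3-{4-[5,7-bis(benzyloxy)-4-oxo-4H-chromen-2-yl]phenoxy}phenyl)-7-methoxy-2,3-dihydro-4H-chromen-4-one, via trimethylsilyl aldol ether 13 (not isolated), via ammonium aldolate 14 (not isolated)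
Conditions: (S,S)-N-spiro bis(binaphthyl)ammonium hydrogen difluoride bearing 3,5-bis(trifluoromethyl)phenyl groups at the 3,3' positions (10 mol%, from the bromide by anion exchange), 4 Å molecular sieves, THF, −78 °C; then −78 → −20 °C; AcOH quench
Reagents that add atoms: none
Why: Proposed new method: fluoride from the catalyst takes the silyl group of 4 to give an ammonium enolate that adds to the formyl carbon of 12 (C2–C3 bond); the benzylic alkoxide 14, stored as silyl ether 13 while 4 is still present, then attacks the fluorine-bearing carbon ortho to the ketone by addition–elimination (O1–C8a bond), and the fluoride it expels starts the next turnover, so that Me3SiF is the only by-product. The closest known reaction types are the Mukaiyama-type aldol addition of silyl enol ethers and silyl nitronates to aromatic aldehydes under chiral quaternary ammonium fluoride or hydrogen difluoride catalysis, the aldol–cyclisation of 1-alkoxy-3-silyloxydienes with aldehydes to 2,3-dihydropyran-4-ones (ring A here plays the part of the alkoxy-bearing double bond, with fluoride as leaving group), and the base-induced closure of β-hydroxy 2-fluoroaryl ketones to chroman-4-ones. Ring C closes by intramolecular nucleophilic aromatic substitution, formally a 6-endo-trig conjugate addition of the alkoxide to the C8a=C4a–C4=O unit followed by loss of fluoride. The only new stereocentre, C2, is set in the C–C bond formation by the chiral cation that is ion-paired with the enolate and must guide it to the Si face of the aldehyde; the ring closure leaves the C2–O bond intact, so (3S)-13 should give (2S)-15. The step needs ring closure to outrun retro-aldol cleavage and β-elimination of the alkoxide: the fluorine is ortho to the activating ketone while the 5-benzyloxy and 7-methoxy groups are meta to the attacked carbon, free alkoxide is present only at catalyst level, and the chiral cation is the only counter-ion, so any alkoxide re-formed after cleavage is again made under its control. Addition to the formyl group is favoured over attack on the flavone, whose C2 is a hindered, fully substituted acceptor position.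

Step 9
Reactants: 15 (2S)-5-(benzyloxy)-2-(4-(benzyloxy)-3-{4-[5,7-bis(benzyloxy)-4-oxo-4H-chromen-2-yl]phenoxy}phenyl)-7-methoxy-2,3-dihydro-4H-chromen-4-one
Product: 16 (2S)-2-{3-[4-(5,7-dihydroxy-4-oxo-4H-chromen-2-yl)phenoxy]-4-hydroxyphenyl}-5-hydroxy-7-methoxy-2,3-dihydro-4H-chromen-4-one
Conditions: H2 (1 atm), 10% Pd/C, EtOAc–THF, rt, stopped at full debenzylation
Reagents that add atoms: none
Why: Catalytic hydrogenolysis of the four benzyl ethers under neutral conditions should leave the methyl ether, the flavone double bond and the base-sensitive C2 stereocentre untouched.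

**Compound list**
1 | 3,5-difluoroanisole | COc1cc(F)cc(F)c1 | starting material
2 | 1-(2,6-difluoro-4-methoxyphenyl)ethanone | CC(=O)c1c(F)cc(OC)cc1F | intermediate
3 | 1-[2-(benzyloxy)-6-fluoro-4-methoxyphenyl]ethanone | CC(=O)c1c(F)cc(OC)cc1OCc1ccccc1 | intermediate
4 | {1-[2-(benzyloxy)-6-fluoro-4-methoxyphenyl]ethenyloxy}trimethylsilane | C=C(O[Si](C)(C)C)c1c(F)cc(OC)cc1OCc1ccccc1 | intermediate
5 | 4-(benzyloxy)-3-hydroxybenzaldehyde | O=Cc1ccc(OCc2ccccc2)c(O)c1 | starting material
6 | 2-(benzyloxy)-5-(1,3-dioxolan-2-yl)phenol | Oc1cc(C2OCCO2)ccc1OCc1ccccc1 | intermediate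
7 | 4-fluorobenzaldehyde | O=Cc1ccc(F)cc1 | starting material
8 | 4-[2-(benzyloxy)-5-(1,3-dioxolan-2-yl)phenoxy]benzaldehyde | O=Cc1ccc(Oc2cc(C3OCCO3)ccc2OCc2ccccc2)cc1 | intermediate
9 | 1-[2,4-bis(benzyloxy)-6-hydroxyphenyl]ethanone | CC(=O)c1c(O)cc(OCc2ccccc2)cc1OCc1ccccc1 | starting material
10 | (E)-1-[2,4-bis(benzyloxy)-6-hydroxyphenyl]-3-{4-[2-(benzyloxy)-5-(1,3-dioxolan-2-yl)phenoxy]phenyl}prop-2-en-1-one | O=C(/C=C/c1ccc(Oc2cc(C3OCCO3)ccc2OCc2ccccc2)cc1)c1c(O)cc(OCc2ccccc2)cc1OCc1ccccc1 | intermediate
11 | 5,7-bis(benzyloxy)-2-{4-[2-(benzyloxy)-5-(1,3-dioxolan-2-yl)phenoxy]phenyl}-4H-chromen-4-one (flavone acetal, not isolated) | O=c1cc(-c2ccc(Oc3cc(C4OCCO4)ccc3OCc3ccccc3)cc2)oc2cc(OCc3ccccc3)cc(OCc3ccccc3)c12 | intermediate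
12 | 4-(benzyloxy)-3-{4-[5,7-bis(benzyloxy)-4-oxo-4H-chromen-2-yl]phenoxy}benzaldehyde | O=Cc1ccc(OCc2ccccc2)c(Oc2ccc(-c3cc(=O)c4c(OCc5ccccc5)cc(OCc5ccccc5)cc4o3)cc2)c1 | intermediate
13 | (3S)-1-[2-(benzyloxy)-6-fluoro-4-methoxyphenyl]-3-(4-(benzyloxy)-3-{4-[5,7-bis(benzyloxy)-4-oxo-4H-chromen-2-yl]phenoxy}phenyl)-3-(trimethylsilyloxy)propan-1-one (not isolated) | COc1cc(F)c(C(=O)C[C@H](O[Si](C)(C)C)c2ccc(OCc3ccccc3)c(Oc3ccc(-c4cc(=O)c5c(OCc6ccccc6)cc(OCc6ccccc6)cc5o4)cc3)c2)c(OCc2ccccc2)c1 | intermediate
14 | (3S)-alkoxide corresponding to 13, anion drawn, counter-ion is the catalyst cation (not isolated) | COc1cc(F)c(C(=O)C[C@H]([O-])c2ccc(OCc3ccccc3)c(Oc3ccc(-c4cc(=O)c5c(OCc6ccccc6)cc(OCc6ccccc6)cc5o4)cc3)c2)c(OCc2ccccc2)c1 | intermediate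
15 | (2S)-5-(benzyloxy)-2-(4-(benzyloxy)-3-{4-[5,7-bis(benzyloxy)-4-oxo-4H-chromen-2-yl]phenoxy}phenyl)-7-methoxy-2,3-dihydro-4H-chromen-4-one | COc1cc(OCc2ccccc2)c2c(c1)O[C@H](c1ccc(OCc3ccccc3)c(Oc3ccc(-c4cc(=O)c5c(OCc6ccccc6)cc(OCc6ccccc6)cc5o4)cc3)c1)CC2=O | intermediate
16 | (2S)-2-{3-[4-(5,7-dihydroxy-4-oxo-4H-chromen-2-yl)phenoxy]-4-hydroxyphenyl}-5-hydroxy-7-methoxy-2,3-dihydro-4H-chromen-4-one | COc1cc(O)c2c(c1)O[C@H](c1ccc(O)c(Oc3ccc(-c4cc(=O)c5c(O)cc(O)cc5o4)cc3)c1)CC2=O | target

**Count**
Total: 9 steps. Longest linear sequence: 6 steps (steps 4–9, from 5 to 16).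

**Steps most likely to fail**

Step 8. The ion-paired aldol addition may show poor facial selectivity. The free alkoxide may also undergo retro-aldol cleavage or β-elimination to the chalcone before the ring closes, which would erode the stereocentre and the yield; residual fluoride may open ring C of the product. The fallback sets out from ketone 3 and aldehyde 12 and uses known chemistry without asymmetric catalysis. The lithium enolate of 3 (LiN(i-Pr)2, THF, −78 °C) is added to 12 and the mixture is quenched cold with AcOH to give the racemic β-hydroxy ketone F1. KOt-Bu in THF at 0 °C then closes ring C by SNAr to the racemic benzyl-protected flavanone F2. Preparative HPLC on a cellulose tris(3,5-dimethylphenylcarbamate) phase separates the enantiomers; the (R)-enantiomer F3 is set aside and the (S)-enantiomer is 15, where the route is rejoined.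

Step 9. Hydrogenation may go too far (saturation of the flavone double bond, hydrogenolysis of the benzylic C2–O1 bond of ring C) or stop short at the hindered benzyl ethers next to the carbonyl groups. The fallback sets out from 15 and replaces reductive cleavage by Lewis-acid dealkylation: BCl3 with pentamethylbenzene as benzyl cation scavenger in CH2Cl2 at −78 °C, then MeOH quench. This should cleave the benzyl ethers and spare the methyl ether, and the route is rejoined at 16.

Step 7. The HI formed may remove the benzyl group next to the flavone carbonyl, or iodine may substitute the electron-rich rings. The fallback sets out from chalcone 10 and is iodine-free and stepwise. NaOAc in refluxing EtOH isomerises 10 to the racemic flavanone acetal F4 by oxa-Michael closure. Pd(O2CCF3)2 (5 mol%) under O2 in DMSO at 80 °C dehydrogenates F4 to flavone acetal 11, now isolated. 2 M HCl in THF then gives 12, where the route is rejoined.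

**Further compounds**
F1 | step 8 | racemic 1-[2-(benzyloxy)-6-fluoro-4-methoxyphenyl]-3-(4-(benzyloxy)-3-{4-[5,7-bis(benzyloxy)-4-oxo-4H-chromen-2-yl]phenoxy}phenyl)-3-hydroxypropan-1-one | COc1cc(F)c(C(=O)CC(O)c2ccc(OCc3ccccc3)c(Oc3ccc(-c4cc(=O)c5c(OCc6ccccc6)cc(OCc6ccccc6)cc5o4)cc3)c2)c(OCc2ccccc2)c1
F2 | step 8 | racemic 5-(benzyloxy)-2-(4-(benzyloxy)-3-{4-[5,7-bis(benzyloxy)-4-oxo-4H-chromen-2-yl]phenoxy}phenyl)-7-methoxy-2,3-dihydro-4H-chromen-4-one | COc1cc(OCc2ccccc2)c2c(c1)OC(c1ccc(OCc3ccccc3)c(Oc3ccc(-c4cc(=O)c5c(OCc6ccccc6)cc(OCc6ccccc6)cc5o4)cc3)c1)CC2=O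
F3 | step 8 | (2R)-5-(benzyloxy)-2-(4-(benzyloxy)-3-{4-[5,7-bis(benzyloxy)-4-oxo-4H-chromen-2-yl]phenoxy}phenyl)-7-methoxy-2,3-dihydro-4H-chromen-4-one | COc1cc(OCc2ccccc2)c2c(c1)O[C@@H](c1ccc(OCc3ccccc3)c(Oc3ccc(-c4cc(=O)c5c(OCc6ccccc6)cc(OCc6ccccc6)cc5o4)cc3)c1)CC2=O
F4 | step 7 | racemic 5,7-bis(benzyloxy)-2-{4-[2-(benzyloxy)-5-(1,3-dioxolan-2-yl)phenoxy]phenyl}-2,3-dihydro-4H-chromen-4-one | O=C1CC(c2ccc(Oc3cc(C4OCCO4)ccc3OCc3ccccc3)cc2)Oc2cc(OCc3ccccc3)cc(OCc3ccccc3)c12
F0 | step 9 | none | none
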